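**Retrosynthetic overview**
1. Last step: a transannular bromonium cyclisation of the ten-membered (E,E)-dienyl acetate 20 makes the C5–C10 bond. This one bond turns the carbocycle into the bromine-bearing ring and the acetoxy/isopropyl-bearing ring (C5–C6–C7–C8–C9–C10), and it adds Br at C1 and OH at C4.
2. Enabling feature: in the bromine-bearing ring the chain Br–C1–C10–C5–C4–O is all-anti (equatorial Br and equatorial C4–O flank the trans ring-fusion bond), which is the imprint of two anti additions to the E-alkenes C1=C10 and C4=C5. The C6 acetate lies 1,3-syn (peri) to the C4 oxygen, so it can deliver that oxygen through a six-membered dioxanylium ring.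
3. 20 comes from dienol 19, whose ten-membered ring is closed at C9–C10 by an intramolecular B-alkyl Suzuki–Miyaura coupling of iodo-trienol 17.
4. 17 carries C6 and C7, the only stereocentres made before the key step. It comes from an anti-selective, phosphoric-acid-catalysed allylboration of iodo-dienal 11 (six steps from methyl acetoacetate and 1-bromobut-2-yne) with (E)-allylboronate 15 (two steps from 3-methylbut-1-yne).
5. Ring order: ten-membered carbocycle (step 10, temporary as such), then in step 12 the temporary dioxanylium ring and both six-membered rings. No ring is formed afterwards.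

Key step: step 12

Remark: locants follow eudesmane numbering (C1 = CHBr, C2/C3 = CH2, C4 = C(OH)CH3, C5 = ring-fusion CH, C6 = CHOAc, C7 = CH-iPr, C8/C9 = CH2, C10 = quaternary ring-fusion C). The sense of induction of (S)-TRIP in step 9 is assigned by analogy with allyl- and crotylboronations of aryl and α,β-unsaturated aldehydes; if it is opposite, (R)-TRIP is used.

**Step 1**
Reactants: 1 methyl acetoacetate; 2 1-bromobut-2-yne
Product: 4 methyl 3-oxooct-6-ynoate, via acetoacetate dianion 3 (not isolated)
Conditions: NaH, THF, 0 °C; n-BuLi, 0 °C; then 2, 0 °C → rt; aq. HCl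
Reagents that add atoms: none
Why: γ-Alkylation of an acetoacetate dianion, in which the more basic terminal carbanion displaces the propargylic bromide by SN2; no stereocentre is formed.

**Step 2**
Reactants: 4 methyl 3-oxooct-6-ynoate
Product: 6 methyl (2Z)-3-[(diethoxyphosphoryl)oxy]oct-2-en-6-ynoate, via sodium enolate 5 (not isolated)
Conditions: NaH, Et2O, 0 °C; (EtO)2P(O)Cl, 0 °C → rt
Reagents that add atoms: diethyl chlorophosphate CCOP(=O)(Cl)OCC
Why: O-Phosphorylation of a β-keto ester enolate, whose sodium chelate between enolate and ester oxygens should fix the Z geometry of the enol phosphate.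

**Step 3**
Reactants: 6 methyl (2Z)-3-[(diethoxyphosphoryl)oxy]oct-2-en-6-ynoate
Product: 7 methyl (2E)-3-methyloct-2-en-6-ynoate
Conditions: Me2CuLi (MeLi, CuI), Et2O, −78 → −45 °C; aq. NH4Cl
Reagents that add atoms: lithium dimethylcuprate [Li+].C[Cu-]C
Why: Stereoretentive cuprate substitution (addition–elimination) of a β-phosphoryloxy enoate puts methyl where the phosphate stood and should give the E-trisubstituted enoate; the unactivated internal alkyne is inert at this temperature.

**Step 4**
Reactants: 7 methyl (2E)-3-methyloct-2-en-6-ynoate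
Product: 8 (2E)-3-methyloct-2-en-6-yn-1-ol
Conditions: DIBAL-H (2.5 equiv), CH2Cl2, −78 → 0 °C; Rochelle salt
Reagents that add atoms: none
Why: 1,2-Reduction of an enoate with DIBAL-H gives the allylic alcohol without touching the alkene, its geometry or the alkyne.

**Step 5**
Reactants: 8 (2E)-3-methyloct-2-en-6-yn-1-ol
Product: 10 (2E,6E)-7-iodo-3-methylocta-2,6-dien-1-ol, via alkenylzirconocene 9 (not isolated)
Conditions: Cp2ZrHCl (3 equiv), THF, rt → 40 °C; I2, THF, 0 °C; aq. Na2S2O3
Reagents that add atoms: iodine II
Why: Hydrozirconation–iodination: Zr–H adds syn, excess reagent equilibrates zirconium to the less hindered methyl-bearing alkyne carbon, and iodinolysis with retention should give the E-vinyl iodide (the OH is only masked as its zirconium alkoxide).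

**Step 6**
Reactants: 10 (2E,6E)-7-iodo-3-methylocta-2,6-dien-1-ol
Product: 11 (2E,6E)-7-iodo-3-methylocta-2,6-dienal
Conditions: MnO2, CH2Cl2, rt
Reagents that add atoms: none
Why: Chemoselective MnO2 oxidation of an allylic alcohol gives the enal with retention of both alkene geometries and of the vinyl iodide.

**Step 7**
Reactants: 12 3-methylbut-1-yne
Product: 13 (E)-4,4,5,5-tetramethyl-2-(3-methylbut-1-en-1-yl)-1,3,2-dioxaborolane
Conditions: HBpin, Cp2ZrHCl (5 mol %), Et3N (5 mol %), sealed tube, 40 °C
Reagents that add atoms: pinacolborane CC1(C)OBOC1(C)C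
Why: Zirconium-catalysed syn hydroboration of a terminal alkyne places boron at the terminal carbon and gives the E-alkenylboronate.

**Step 8**
Reactants: 13 (E)-4,4,5,5-tetramethyl-2-(3-methylbut-1-en-1-yl)-1,3,2-dioxaborolane
Product: 15 (E)-4,4,5,5-tetramethyl-2-(4-methylpent-2-en-1-yl)-1,3,2-dioxaborolane, via chloromethyl boronate complex 14 (not isolated)
Conditions: BrCH2Cl, n-BuLi, THF, −78 °C → rt
Reagents that add atoms: bromochloromethane ClCBr
Why: Matteson homologation: LiCH2Cl adds to boron and the alkenyl group migrates 1,2 with loss of chloride, which inserts one CH2 and keeps the E geometry.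

**Step 9**
Reactants: 11 (2E,6E)-7-iodo-3-methylocta-2,6-dienal; 15 (E)-4,4,5,5-tetramethyl-2-(4-methylpent-2-en-1-yl)-1,3,2-dioxaborolane
Product: 17 (3S,4S,5E,9E)-10-iodo-6-methyl-3-(propan-2-yl)undeca-1,5,9-trien-4-ol, via pinacol borate ester 16 (not isolated)
Conditions: (S)-TRIP (5 mol %), 4 Å MS, toluene, −30 °C; aq. NaHCO3
Reagents that add atoms: none
Why: Chiral-phosphoric-acid-catalysed allylboration through a closed Zimmerman–Traxler chair, in which the E-boronate places isopropyl equatorial and sets the anti C6–OH/C7–iPr relationship, while the catalyst–boronate hydrogen-bond complex should select the Si face of the enal and set C6 as S.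

**Step 10**
Reactants: 17 (3S,4S,5E,9E)-10-iodo-6-methyl-3-(propan-2-yl)undeca-1,5,9-trien-4-ol
Product: 19 (1S,2E,6E,10R)-3,7-dimethyl-10-(propan-2-yl)cyclodeca-2,6-dien-1-ol, via bis-boryl intermediate 18 (not isolated)
Conditions: 9-BBN-H (2.3 equiv), THF, 0 °C → rt; then slow addition to Pd(dppf)Cl2 (15 mol %), AsPh3, Cs2CO3, DMF–THF–H2O, 45 °C, 2 mM
Reagents that add atoms: none
Why: 9-BBN hydroborates only the monosubstituted alkene and transiently borylates the OH, and the intramolecular B-alkyl Suzuki–Miyaura coupling at high dilution joins C9 to C10 with retention of the vinyl iodide geometry, so both ring alkenes are E and no stereocentre is touched.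

**Step 11**
Reactants: 19 (1S,2E,6E,10R)-3,7-dimethyl-10-(propan-2-yl)cyclodeca-2,6-dien-1-ol
Product: 20 (1S,2E,6E,10R)-3,7-dimethyl-10-(propan-2-yl)cyclodeca-2,6-dien-1-yl acetate
Conditions: Ac2O, Et3N, DMAP (cat.), CH2Cl2, 0 °C → rt
Reagents that add atoms: acetic anhydride CC(=O)OC(C)=O
Why: DMAP-catalysed acylation of the secondary alcohol proceeds at oxygen with retention at C6 under non-acidic conditions that spare the acid-sensitive 1,5-diene.

**Step 12**
Reactants: 20 (1S,2E,6E,10R)-3,7-dimethyl-10-(propan-2-yl)cyclodeca-2,6-dien-1-yl acetate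
Product: 22 austradiol acetate, via dioxanylium ion 21 (not isolated)
Conditions: NBS (1.05 equiv), acetone–H2O 4:1, −10 → 0 °C, dark
Reagents that add atoms: N-bromosuccinimide O=C1CCC(=O)N1Br; water O
Why: NBS transfers Br+ to the outer face of the electron-richer C1=C10 alkene, C5 of the facing C4=C5 alkene opens the bromonium ion at tertiary C10, and the C4 cation is taken from the outer face by the carbonyl oxygen of the C6 acetate (direct capture by water leads to the same product) to give dioxanylium ion 21, which water opens through its hemiorthoester to the free tertiary C4–OH and the acetate on the less hindered secondary C6–O. The closest known reaction type is the electrophile-induced (NBS, H+, Hg2+) transannular cyclisation of (E,E)-germacra-1(10),4-dienes to trans-eudesmanes, joined here to classical neighbouring-group participation of an ester. The one new C5–C10 bond closes the bromine-bearing ring 6-endo (both alkenes lie inside it) and the acetoxy/isopropyl-bearing ring 6-exo (C1 and C4 stay outside it), while the temporary dioxanylium ring closes 6-exo at C4. C1 and C10 follow from anti addition of Br and C5 to the E-C1=C10 alkene, C5 and C4 from anti addition of C10 and O to the E-C4=C5 alkene, and the crossed chair–chair conformer makes the fusion trans with equatorial Br, equatorial C4–O and both methyl groups axial. The sense relative to C6 and C7 is fixed by C6: A(1,3) strain with the C4 methyl group keeps H6 in the alkene plane, so C7 (and with it C10) sits on one face of C4=C5 and the acetate on the other, whereas the opposite planar-chiral conformer would place the acetate axial between two axial methyl groups, a far higher price than the axial isopropyl group accepted at C7. The step needs site selectivity for C1=C10 (secured by the deactivating allylic acetate on C4=C5), opening at C10 and not C1 (tertiary versus secondary carbon) and oxygen capture faster than proton loss from C4 (intramolecular acetate in an aqueous medium).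

**Compound list**
1 | methyl acetoacetate | CC(=O)CC(=O)OC | starting material
2 | 1-bromobut-2-yne | CC#CCBr | starting material
3 | sodium lithium dianion of methyl acetoacetate | [Na+].[Li+].C=C([O-])C=C([O-])OC | intermediate
4 | methyl 3-oxooct-6-ynoate | CC#CCCC(=O)CC(=O)OC | intermediate
5 | sodium (Z)-enolate of 4 | [Na+].CC#CCC/C([O-])=C/C(=O)OC | intermediate
6 | methyl (2Z)-3-[(diethoxyphosphoryl)oxy]oct-2-en-6-ynoate | CC#CCC/C(=C/C(=O)OC)OP(=O)(OCC)OCC | intermediate
7 | methyl (2E)-3-methyloct-2-en-6-ynoate | CC#CCC/C(C)=C/C(=O)OC | intermediate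
8 | (2E)-3-methyloct-2-en-6-yn-1-ol | CC#CCC/C(C)=C/CO | intermediate
9 | (E)-alkenylzirconocene chloride of 8, OH masked as zirconocene chloride alkoxide | C/C(=C\CC/C(C)=C/CO[Zr](Cl)(C1C=CC=C1)C1C=CC=C1)[Zr](Cl)(C1C=CC=C1)C1C=CC=C1 | intermediate
10 | (2E,6E)-7-iodo-3-methylocta-2,6-dien-1-ol | C/C(I)=C\CC/C(C)=C/CO | intermediate
11 | (2E,6E)-7-iodo-3-methylocta-2,6-dienal | C/C(I)=C\CC/C(C)=C/C=O | intermediate
12 | 3-methylbut-1-yne | CC(C)C#C | starting material
13 | (E)-4,4,5,5-tetramethyl-2-(3-methylbut-1-en-1-yl)-1,3,2-dioxaborolane | CC(C)/C=C/B1OC(C)(C)C(C)(C)O1 | intermediate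
14 | lithium (chloromethyl)(alkenyl)boronate complex of 13 | [Li+].CC(C)/C=C/[B-]1(CCl)OC(C)(C)C(C)(C)O1 | intermediate
15 | (E)-4,4,5,5-tetramethyl-2-(4-methylpent-2-en-1-yl)-1,3,2-dioxaborolane | CC(C)/C=C/CB1OC(C)(C)C(C)(C)O1 | intermediate
16 | pinacol borate ester of 17 | C=C[C@H](C(C)C)[C@H](OB1OC(C)(C)C(C)(C)O1)/C=C(\C)CC/C=C(\C)I | intermediate
17 | (3S,4S,5E,9E)-10-iodo-6-methyl-3-(propan-2-yl)undeca-1,5,9-trien-4-ol | C=C[C@H](C(C)C)[C@H](O)/C=C(\C)CC/C=C(\C)I | intermediate
18 | C-(9-BBN), O-(9-BBN) adduct of 17 | B1(CC[C@H](C(C)C)[C@H](OB2C3CCCC2CCC3)/C=C(\C)CC/C=C(\C)I)C2CCCC1CCC2 | intermediate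
19 | (1S,2E,6E,10R)-3,7-dimethyl-10-(propan-2-yl)cyclodeca-2,6-dien-1-ol | CC(C)[C@H]1CC/C(C)=C/CC/C(C)=C/[C@H]1O | intermediate
20 | (1S,2E,6E,10R)-3,7-dimethyl-10-(propan-2-yl)cyclodeca-2,6-dien-1-yl acetate | CC(C)[C@H]1CC/C(C)=C/CC/C(C)=C/[C@H]1OC(C)=O | intermediate
21 | 2-methyl-1,3-dioxan-2-ylium ion bridging C4–O and C6–O of the trans-fused bromodecalin | CC1=[O+][C@]2(C)CC[C@@H](Br)[C@]3(C)CC[C@H](C(C)C)[C@H](O1)[C@@H]23 | intermediate
22 | austradiol acetate, (1S,2R,4aR,5R,8R,8aS)-5-bromo-8-hydroxy-4a,8-dimethyl-2-(propan-2-yl)decahydronaphthalen-1-yl acetate | CC(=O)O[C@H]1[C@@H](C(C)C)CC[C@@]2(C)[C@H](Br)CC[C@@](C)(O)[C@H]12 | target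

**Total steps:** 12. **Longest linear sequence:** 10 (steps 1–6 and 9–12).

**Steps most likely to fail**

Step 10 (ring closure to the ten-membered diene). Oligomerisation, protodeboronation and β-hydride elimination may outrun the slow closure of the strained palladacycle, and the aqueous base may erode material during the long addition. The fallback sets out from 17 and comes back at 19; it replaces the borane by a preformed organozinc on a protected substrate.
- 17 is silylated (TBSOTf, 2,6-lutidine) to the silyl ether F1.
- F1 is hydroborated and oxidised (9-BBN-H; NaBO3) to the primary alcohol F2.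
- F2 is converted under Appel conditions (I2, PPh3, imidazole) into the alkyl iodide F3.
- Zinc is inserted selectively into the sp3 C–I bond (Zn, LiCl, THF) to give the alkylzinc iodide F4.
- F4 is added slowly to a Pd(0) catalyst in an anhydrous, base-free intramolecular Negishi coupling with faster transmetalation, giving the macrocyclic silyl ether F5.
- TBAF then releases 19.

Step 12 (key step). Four things may go wrong: proton loss from the C4 cation instead of oxygen capture, competing attack of Br+ on C4=C5, reaction through the other planar-chiral conformer, or collapse of the hemiorthoester with the acetyl group left on the tertiary oxygen. The fallback sets out from 19 and comes back at 22; it uses a non-migrating internal terminator and a non-aqueous bromonium source.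
- 19 is converted (Boc2O, DMAP) into the tert-butyl carbonate F6.
- F6 is cyclised with bromodiethylsulfonium bromopentachloroantimonate (MeNO2, −25 °C) in a carbonate-terminated halonium cyclisation to the bromo cyclic carbonate F7.
- Methanolysis (K2CO3, MeOH) gives the diol F8.
- Ac2O/pyridine acetylates only the secondary C6–OH to give 22.

Step 9 (allylboration). The hindered γ-isopropyl boronate and the β,β-disubstituted enal may react slowly, with poor facial selectivity from the catalyst. The anti relationship comes from the boronate geometry and is less at risk. The fallback sets out from 11 and 15 and comes back at 17.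
- The uncatalysed allylboration (toluene, rt; hydrolytic work-up) should give the anti adduct as a racemate, that is 17 together with its enantiomer F9.
- A Sharpless kinetic resolution (Ti(OiPr)4, D-(−)-DIPT, TBHP 0.6 equiv, 4 Å MS, CH2Cl2, −20 °C) should convert the fast-reacting F9 into the erythro epoxy alcohol F10.
- 17 is left behind for chromatographic separation.

**Further compounds**
F1 | step 10 | tert-butyldimethylsilyl ether of 17 | C=C[C@H](C(C)C)[C@H](O[Si](C)(C)C(C)(C)C)/C=C(\C)CC/C=C(\C)I
F2 | step 10 | primary alcohol from hydroboration–oxidation of F1 | OCC[C@H](C(C)C)[C@H](O[Si](C)(C)C(C)(C)C)/C=C(\C)CC/C=C(\C)I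
F3 | step 10 | primary alkyl iodide from F2 | ICC[C@H](C(C)C)[C@H](O[Si](C)(C)C(C)(C)C)/C=C(\C)CC/C=C(\C)I
F4 | step 10 | alkylzinc iodide from F3 | I[Zn]CC[C@H](C(C)C)[C@H](O[Si](C)(C)C(C)(C)C)/C=C(\C)CC/C=C(\C)I
F5 | step 10 | tert-butyldimethylsilyl ether of 19 | CC(C)[C@H]1CC/C(C)=C/CC/C(C)=C/[C@H]1O[Si](C)(C)C(C)(C)C
F6 | step 12 | tert-butyl carbonate of 19 | CC(C)[C@H]1CC/C(C)=C/CC/C(C)=C/[C@H]1OC(=O)OC(C)(C)C
F7 | step 12 | bromo cyclic carbonate (1,3-dioxan-2-one bridging C4–O and C6–O) | O=C1O[C@]2(C)CC[C@@H](Br)[C@]3(C)CC[C@H](C(C)C)[C@H](O1)[C@@H]23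
F8 | step 12 | bromo diol (deacetyl target) | O[C@H]1[C@@H](C(C)C)CC[C@@]2(C)[C@H](Br)CC[C@@](C)(O)[C@H]12
F9 | step 9 | enantiomer of 17 | C=C[C@@H](C(C)C)[C@@H](O)/C=C(\C)CC/C=C(\C)I
F10 | step 9 | erythro epoxy alcohol from F9 | C=C[C@@H](C(C)C)[C@@H](O)[C@H]1O[C@]1(C)CC/C=C(\C)I
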